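**Strategy.** The pyrrole ring of the indole is cut at C3–C3a and N1–C2. The feature exploited is the indole C2–C3 unit, which holds the 2-aminopyrimidin-4-yl ring at C3 and nothing but hydrogen at C2: it is read as an unsymmetrical alkyne whose C2 end wears a removable trimethylsilyl group. One palladium-catalysed Larock heteroannulation joins 4,5-dibromo-2-iodoaniline to 4-[(trimethylsilyl)ethynyl]pyrimidin-2-amine, forging both bonds and the five-membered ring while the iodine position locks the 5,6-dibromo pattern on the benzene ring. Each partner is one step from a commercial compound, and a single fluoride protodesilylation at C2 then delivers meridianin F.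

Key step: step 3

Assumption: meridianin F has no stereogenic element, so the requirement of a single enantiomer is met by the constitution alone and no step needs stereocontrol.

**Step 1**
Reactants: 1 3,4-dibromoaniline
Product: 2 4,5-dibromo-2-iodoaniline
Conditions: NIS (1.05 equiv), AcOH, 20 °C, dark
Reagents that add atoms: N-iodosuccinimide, O=C1CCC(=O)N1I
Why: Electrophilic aromatic iodination of an aniline, in which the position para to NH2 is occupied by bromine and, of the two ortho positions, C6 is open and para to the C3 bromine whereas C2 is wedged between NH2 and Br, so mono-iodination should give the 2-iodo-4,5-dibromo pattern.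

**Step 2**
Reactants: 3 2-amino-4-chloropyrimidine; 4 trimethylsilylacetylene
Product: 5 4-[(trimethylsilyl)ethynyl]pyrimidin-2-amine
Conditions: PdCl2(PPh3)2 (3 mol %), CuI (6 mol %), Et3N, THF, 60 °C, sealed vessel
Reagents that add atoms: none
Why: Sonogashira coupling, in which the C4–Cl bond is activated for oxidative addition by the two ring nitrogens, the free 2-amino group is tolerated, and the silyl cap keeps the other alkyne terminus from reacting.

**Step 3**
Reactants: 2 4,5-dibromo-2-iodoaniline; 5 4-[(trimethylsilyl)ethynyl]pyrimidin-2-amine (1.3 equiv)
Product: 6 4-[5,6-dibromo-2-(trimethylsilyl)-1H-indol-3-yl]pyrimidin-2-amine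
Conditions: Pd(OAc)2 (5 mol %), LiCl (1 equiv), Na2CO3 (3 equiv), dry degassed DMF, 100 °C
Reagents that add atoms: none
Why: This is a Larock indole synthesis, a known heteroannulation of o-iodoanilines with aryl- and heteroaryl(trialkylsilyl)acetylenes. Pd(0) formed from Pd(OAc)2 adds oxidatively to the C–I bond of 2, and alkyne 5 then undergoes syn-carbopalladation in which the aryl carbon (future C3a) bonds to the pyrimidinyl-bearing alkyne carbon (future C3) and palladium to the silyl-bearing carbon (future C2). The aniline nitrogen displaces halide on palladium to give a six-membered azapalladacycle, and C(sp2)–N reductive elimination forms N1–C2, so the pyrrole ring closes as a formal [3+2] annulation by contraction of the palladacycle and not by an exo or endo nucleophilic cyclisation. No stereocentre is created. Chemoselectivity for C–I over the two C–Br bonds rests on the much faster oxidative addition of the iodide to phosphine-free, chloride-ligated Pd(0), with heating stopped once 2 is consumed. Regioselectivity rests on the bulky SiMe3 group, which prefers the carbon bound to palladium and therefore ends next to nitrogen, while sparingly soluble Na2CO3 in dry DMF is chosen so that the base-labile C(sp)–Si bond of the electron-poor alkyne survives until insertion.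

**Step 4**
Reactants: 6 4-[5,6-dibromo-2-(trimethylsilyl)-1H-indol-3-yl]pyrimidin-2-amine
Product: 7 meridianin F, 4-(5,6-dibromo-1H-indol-3-yl)pyrimidin-2-amine
Conditions: TBAF (1 M in THF, 3 equiv), THF, 65 °C; aq. NH4Cl
Reagents that add atoms: none
Why: Fluoride-induced protodesilylation of a 2-silylindole, in which fluoride attacks silicon and the C2–Si bond, polarised by the adjacent ring nitrogen and the electron-withdrawing 3-pyrimidinyl group, is cleaved and protonated by water while the aryl bromides and the aminopyrimidine are inert to TBAF.

**Compound list**
1 | 3,4-dibromoaniline | Nc1ccc(Br)c(Br)c1 | starting material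
2 | 4,5-dibromo-2-iodoaniline | Nc1cc(Br)c(Br)cc1I | intermediate
3 | 2-amino-4-chloropyrimidine (4-chloropyrimidin-2-amine) | Nc1nccc(Cl)n1 | starting material
4 | trimethylsilylacetylene (ethynyltrimethylsilane) | C#C[Si](C)(C)C | starting material
5 | 4-[(trimethylsilyl)ethynyl]pyrimidin-2-amine | C[Si](C)(C)C#Cc1ccnc(N)n1 | intermediate
6 | 4-[5,6-dibromo-2-(trimethylsilyl)-1H-indol-3-yl]pyrimidin-2-amine | C[Si](C)(C)c1[nH]c2cc(Br)c(Br)cc2c1-c1ccnc(N)n1 | intermediate
7 | meridianin F, 4-(5,6-dibromo-1H-indol-3-yl)pyrimidin-2-amine | Nc1nccc(-c2c[nH]c3cc(Br)c(Br)cc23)n1 | target

**Step count.** Total: 4 steps. Longest linear sequence: 3 steps (1 → 2 → 6 → 7, or equally 3 → 5 → 6 → 7).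

**Steps most likely to fail**

1. Step 3 (key step). Three processes may undermine it:
   - Base-induced loss of the silyl cap from the electron-poor alkyne before insertion, followed by terminal-alkyne coupling.
   - Erosion or reversal of the insertion regiochemistry, because the acceptor character of the pyrimidinyl alkyne carbon works against the steric bias of silicon.
   - Sequestration of palladium by the aminopyrimidine, or late oxidative addition into a C–Br bond.

   The fallback sets out from 2 and comes back to the route at the target 7:
   - Sonogashira coupling of 2 with 4 at the C–I bond (PdCl2(PPh3)2, CuI, Et3N, THF, 20 °C) should give 4,5-dibromo-2-[(trimethylsilyl)ethynyl]aniline F1.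
   - K2CO3 in MeOH should remove silicon to give 4,5-dibromo-2-ethynylaniline F2.
   - Trifluoroacetic anhydride and pyridine in CH2Cl2 should give N-(4,5-dibromo-2-ethynylphenyl)-2,2,2-trifluoroacetamide F3.
   - In parallel, 3 is treated with 57 % aqueous HI at 20 °C to give 4-iodopyrimidin-2-amine F4, whose C–I bond reacts with Pd(0) well below the temperature at which the aryl bromides do.
   - A Cacchi aminopalladation–reductive elimination of F3 with F4 (Pd2(dba)3, K2CO3, DMSO, 40–60 °C) should give 1-[3-(2-aminopyrimidin-4-yl)-5,6-dibromo-1H-indol-1-yl]-2,2,2-trifluoroethan-1-one F5. The pyrimidinylpalladium(II) iodide activates the alkyne, the amide nitrogen attacks anti in a 5-endo-dig closure, and reductive elimination places the pyrimidine at C3.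
   - The N-trifluoroacetyl group of F5 is removed in the same flask with MeOH and K2CO3 to give 7.

   Regiochemistry is then fixed by the mechanism instead of by sterics, and no C2 silyl group has to be removed.

2. Step 4. Cleavage of the C2–Si bond may stall because TBAF first deprotonates N1–H and the resulting indolide resists fluoride attack at silicon; the polar product may also be hard to separate from ammonium salts. The fallback sets out from 6 and comes back at 7, and it changes the trigger from a nucleophile at silicon to an electrophile on the heterocycle. HCl in MeOH at 50 °C protonates the pyrimidine, and in the resulting vinylogous amidinium C2 behaves as an α-silyl iminium carbon. Methanol or chloride then strips silicon from it, as in the desilylation of 2-silylazolium salts, and NaHCO3 work-up returns 7. No new compound is made (F0).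

3. Step 2. Slow oxidative addition into the C–Cl bond of the donor-substituted, metal-binding aminopyrimidine may let copper-mediated alkyne homocoupling and amine-induced loss of the silyl cap take over. The fallback sets out from 3 and comes back at 5. It replaces the copper acetylide and amine base with a preformed tin acetylide in a Stille coupling: 3 with tributyl[(trimethylsilyl)ethynyl]stannane (CCCC[Sn](CCCC)(CCCC)C#C[Si](C)(C)C), Pd(PPh3)4, toluene, 100 °C. This should give 5 under neutral, copper-free conditions. No new compound is made (F0).

**Further compounds**
F1 | step 3 | 4,5-dibromo-2-[(trimethylsilyl)ethynyl]aniline | C[Si](C)(C)C#Cc1cc(Br)c(Br)cc1N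
F2 | step 3 | 4,5-dibromo-2-ethynylaniline | C#Cc1cc(Br)c(Br)cc1N
F3 | step 3 | N-(4,5-dibromo-2-ethynylphenyl)-2,2,2-trifluoroacetamide | C#Cc1cc(Br)c(Br)cc1NC(=O)C(F)(F)F
F4 | step 3 | 4-iodopyrimidin-2-amine | Nc1nccc(I)n1
F5 | step 3 | 1-[3-(2-aminopyrimidin-4-yl)-5,6-dibromo-1H-indol-1-yl]-2,2,2-trifluoroethan-1-one | Nc1nccc(-c2cn(C(=O)C(F)(F)F)c3cc(Br)c(Br)cc23)n1
F0 | step 4 | none | none
F0 | step 2 | none | none
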